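**Direct plan and its weak points**

A direct plan would acylate 1,2,3,5-tetramethoxybenzene A1 with a methoxyacetyl donor and cleave one carbonyl-flanking ether with a boron trihalide to the hydroxy ketone A2. It would then close 3,5,7,8-tetramethoxychromone A3 with a formamide acetal, zincate C2 with TMPZnCl·LiCl and cross-couple with 1-bromo-2,4-dimethoxybenzene A4 to the fully methylated flavone A5, and end with Lewis-acid cleavage of the 5-OMe group.
- The mono-demethylation that would lead from the acylated A1 to A2: two methoxy groups flank the carbonyl and both can chelate boron, so the 5,7,8 (against 5,6,7) pattern would rest on a small buttressing preference.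
- The C2 metalation and Negishi arylation of A3: a 2-metalated chromone can ring-open, A4 is an ortho-substituted, electron-rich bromide that is slow in oxidative addition, and the only C–C bond to ring B would come late on the most advanced intermediate.
- The last 5-O-demethylation of A5: one of six methyl ethers would have to fall selectively although the 3-OMe can chelate too, and the ring A oxygens of A1 would be methylated and unmasked twice, which builds nothing.

**Retrosynthetic overview of the new route**

- The feature used is the para pair O5/O8 on ring A, which flanks the fusion carbons C4a/C8a: it marks ring A as a masked 2-acyl-5-methoxybenzoquinone in which C8a is electrophilic.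
- Key disconnection: the aryl ether bond O1–C8a of ring C, formed by oxa-Michael addition of a diketone enol to the quinone made in the flask from the open-chain diketone 6.
- Ring order: rings A and B are bought and joined at C2–C3 by a Claisen-type acylation; ring C closes last, at O1–C8a instead of O1–C2, and no chromone is metalated or cross-coupled.
- The closure gives the 5-OH chelated and the 8-OH free, and the only electrophilic quinone CH fixes the 5,7,8 pattern. This removes both the regiochemical ether cleavage and the late demethylation; the oxidative loss of two methyl groups is the activation for ring closure, and one methyl is returned.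

Key step: step 3

Remark on the chemistry: the target is achiral; diketone 6 forms as a racemate at C2 and is used as such, its stereocentre disappearing in step 3. Compounds 1, 2 and 4 are taken to be commercial.

**Route**

Step 1
Reactants: 1 1,2,4-trimethoxybenzene; 2 methoxyacetic acid
Product: 3 2-methoxy-1-(2,4,5-trimethoxyphenyl)ethan-1-one
Conditions: 2 (1.2 equiv), (CF3CO)2O (2 equiv), 85% H3PO4 (cat.), CH2Cl2, 0 °C → rt
Reagents that add atoms: none
Why: Friedel–Crafts acylation by the mixed trifluoroacetic anhydride of 2 should occur at C5 of 1, the only free position that is para to one methoxy group and ortho to another, and the mild acyl donor avoids the decarbonylation and ether cleavage that an acid chloride with AlCl3 would risk.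

Step 2
Reactants: 3 2-methoxy-1-(2,4,5-trimethoxyphenyl)ethan-1-one; 4 2,4-dimethoxybenzoyl chloride
Product: 6 1-(2,4-dimethoxyphenyl)-2-methoxy-3-(2,4,5-trimethoxyphenyl)propane-1,3-dione, via lithium enolate 5 (not isolated)
Conditions: LiN(SiMe3)2 (2.2 equiv), THF, −78 °C; then 4 (1.05 equiv), −78 → 0 °C; 1 M HCl work-up
Reagents that add atoms: none
Why: Claisen-type C-acylation of the chelated Z lithium enolate of the α-methoxy ketone by the acid chloride, driven by deprotonation of the more acidic 1,3-diketone by the second equivalent of base, forms the C2–C3 bond that links rings A and B; the new stereocentre is racemic and of no consequence.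

Step 3
Reactants: 6 1-(2,4-dimethoxyphenyl)-2-methoxy-3-(2,4,5-trimethoxyphenyl)propane-1,3-dione
Product: 9 2-(2,4-dimethoxyphenyl)-5,8-dihydroxy-3,7-dimethoxy-4H-chromen-4-one, via acylbenzoquinone 7 (not isolated), via flavonequinone 8 (not isolated)
Conditions: (NH4)2Ce(NO3)6 (4.5 equiv), MeCN–H2O (3:1), 0 °C → rt; then aqueous Na2S2O4, EtOAc, Ar
Reagents that add atoms: water, O
Why: Tetravalent cerium oxidises ring A of 6, the only ring with para-related methoxy groups, to its radical cation; water attacks the two ipso carbons and two molecules of methanol leave (oxidative demethylation of a 1,4-dimethoxyarene), which gives 2-acyl-5-methoxybenzoquinone 7 and turns the former arene carbon C8a from a nucleophilic into an electrophilic centre. The enol oxygen of the 1,3-diketone (enolisation catalysed by the HNO3 set free) then adds 6-endo-trig to that quinone CH carbon, which is β to the ring carbonyl and to the side-chain carbonyl, and tautomerisation to the aromatic hydroquinone makes the closure of ring C at O1–C8a irreversible; the closest known reaction types are the cyclisation of (2-hydroxybenzoyl)benzoquinones to xanthones and of (3-oxoalkanoyl)naphthoquinones to pyranonaphthoquinones by intramolecular oxa-Michael addition. Site selectivity is secured by the substrate: the other quinone CH is the electron-rich β carbon of the methoxy enol ether, attack by the diketone carbon would need a four-membered ring, addition to the ring carbonyl is reversible, and the classical closure through an ortho phenol is impossible because no phenol is free before ring C exists. The excess oxidant carries the first-formed hydroquinone on to chromenetrione 8, so that redox exchange between it and unreacted 7 cannot strand material, and Na2S2O4 should return all of it to 9. The two hydroxyl groups are thereby born different, the 5-OH chelated to C4=O and the 8-OH free, and no stereocentre is formed.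

Step 4
Reactants: 9 2-(2,4-dimethoxyphenyl)-5,8-dihydroxy-3,7-dimethoxy-4H-chromen-4-one
Product: 10 2-(2,4-dimethoxyphenyl)-5-hydroxy-3,7,8-trimethoxy-4H-chromen-4-one (5-hydroxy-3,7,8,2′,4′-pentamethoxyflavone)
Conditions: MeI (1.1 equiv), K2CO3 (1.2 equiv), degassed acetone, Ar, rt → 40 °C
Reagents that add atoms: iodomethane, CI
Why: Williamson O-methylation (SN2 on MeI) with a weak base should take only the free 8-OH, because the peri 5-OH is locked in a hydrogen bond to C4=O and is much less acidic and less nucleophilic, as in the classical partial methylation of 5-hydroxyflavones.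

**Compound list**

1 | 1,2,4-trimethoxybenzene | COc1ccc(OC)c(OC)c1 | starting material
2 | methoxyacetic acid | COCC(=O)O | starting material
3 | 2-methoxy-1-(2,4,5-trimethoxyphenyl)ethan-1-one | COCC(=O)c1cc(OC)c(OC)cc1OC | intermediate
4 | 2,4-dimethoxybenzoyl chloride | COc1ccc(C(=O)Cl)c(OC)c1 | starting material
5 | lithium (Z)-2-methoxy-1-(2,4,5-trimethoxyphenyl)ethen-1-olate (O–Li and OMe cis, chelated) | [Li+].[O-]/C(=C\OC)c1cc(OC)c(OC)cc1OC | intermediate (not isolated)
6 | 1-(2,4-dimethoxyphenyl)-2-methoxy-3-(2,4,5-trimethoxyphenyl)propane-1,3-dione (racemic at C2) | COc1ccc(C(=O)C(OC)C(=O)c2cc(OC)c(OC)cc2OC)c(OC)c1 | intermediate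
7 | 2-[3-(2,4-dimethoxyphenyl)-2-methoxy-3-oxopropanoyl]-5-methoxycyclohexa-2,5-diene-1,4-dione | COc1ccc(C(=O)C(OC)C(=O)C2=CC(=O)C(OC)=CC2=O)c(OC)c1 | intermediate (not isolated)
8 | 2-(2,4-dimethoxyphenyl)-3,7-dimethoxy-4H-chromene-4,5,8-trione | COC1=CC(=O)C2=C(OC(c3ccc(OC)cc3OC)=C(OC)C2=O)C1=O | intermediate (not isolated)
9 | 2-(2,4-dimethoxyphenyl)-5,8-dihydroxy-3,7-dimethoxy-4H-chromen-4-one | COc1ccc(-c2oc3c(O)c(OC)cc(O)c3c(=O)c2OC)c(OC)c1 | intermediate
10 | 2-(2,4-dimethoxyphenyl)-5-hydroxy-3,7,8-trimethoxy-4H-chromen-4-one | COc1ccc(-c2oc3c(OC)c(OC)cc(O)c3c(=O)c2OC)c(OC)c1 | target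

**Step count and risks**

Total step count: 4. Longest linear sequence: 4.

Steps most likely to fail:

Step 3. The risks are these: tetravalent cerium may attack the enolisable diketone or ring B; the 4,5-methoxy pair may be lost to give an ortho-quinone; or the enolised side chain may undergo internal redox tautomerisation against the quinone before the ring closes. The fallback would reach the quinone from a free hydroquinone under neutral conditions instead of by oxidative demethylation. It sets out from 2. Acylation of commercial 2-methoxybenzene-1,4-diol F1 with 2 (BF3·OEt2, 80 °C), para to the methoxy group, should give 1-(2,5-dihydroxy-4-methoxyphenyl)-2-methoxyethan-1-one F2. LiN(SiMe3)2 (4.2 equiv, THF, −78 °C) followed by 4 should C-aroylate the enolate in the presence of the two lithium phenoxides and give 1-(2,5-dihydroxy-4-methoxyphenyl)-3-(2,4-dimethoxyphenyl)-2-methoxypropane-1,3-dione F3. This compound must be kept away from strong acid, which would close it the classical way through its ortho phenol. Ag2O (excess, MgSO4, CH2Cl2, rt) should oxidise F3 to acylbenzoquinone 7, where the fallback comes back to the route; ring closure and Na2S2O4 then lead to 9.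

Step 2. The risks are O-acylation of the enolate, double acylation, or sluggish reaction of the hindered, electron-rich acid chloride. The fallback replaces the acylation by aldol addition and oxidation and sets out from 3. Its lithium enolate (LiN(iPr)2, THF, −78 °C) should add to 2,4-dimethoxybenzaldehyde F4 to give 3-(2,4-dimethoxyphenyl)-3-hydroxy-2-methoxy-1-(2,4,5-trimethoxyphenyl)propan-1-one F5 as a diastereomer mixture of no consequence. Dess–Martin periodinane (CH2Cl2, rt) should oxidise it to 6, where the route is rejoined.

Step 4. The risks are methylation also at the chelated 5-OH, or aerial oxidation of the hydroquinone anion back to 8. The fallback gives up the partial methylation and sets out from 9. Exhaustive methylation (Me2SO4 in excess, K2CO3, acetone, reflux, a trace of Na2S2O4) should give 2-(2,4-dimethoxyphenyl)-3,5,7,8-tetramethoxy-4H-chromen-4-one F6, the same compound as A5. BCl3 (CH2Cl2, −78 → 0 °C) should then cleave only the 5-OMe through the six-membered boron chelate with C4=O and give 10. This re-imports the late selective demethylation criticised in the direct plan and is kept only as a reserve.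

**Further compounds**

F1 | step 3 | 2-methoxybenzene-1,4-diol | COc1cc(O)ccc1O
F2 | step 3 | 1-(2,5-dihydroxy-4-methoxyphenyl)-2-methoxyethan-1-one | COCC(=O)c1cc(O)c(OC)cc1O
F3 | step 3 | 1-(2,5-dihydroxy-4-methoxyphenyl)-3-(2,4-dimethoxyphenyl)-2-methoxypropane-1,3-dione (racemic at C2) | COc1ccc(C(=O)C(OC)C(=O)c2cc(O)c(OC)cc2O)c(OC)c1
F4 | step 2 | 2,4-dimethoxybenzaldehyde | COc1ccc(C=O)c(OC)c1
F5 | step 2 | 3-(2,4-dimethoxyphenyl)-3-hydroxy-2-methoxy-1-(2,4,5-trimethoxyphenyl)propan-1-one (mixture of diastereomers) | COc1ccc(C(O)C(OC)C(=O)c2cc(OC)c(OC)cc2OC)c(OC)c1
F6 | step 4 | 2-(2,4-dimethoxyphenyl)-3,5,7,8-tetramethoxy-4H-chromen-4-one | COc1ccc(-c2oc3c(OC)c(OC)cc(OC)c3c(=O)c2OC)c(OC)c1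
A1 | direct plan | 1,2,3,5-tetramethoxybenzene | COc1cc(OC)c(OC)c(OC)c1
A2 | direct plan | 1-(2-hydroxy-3,4,6-trimethoxyphenyl)-2-methoxyethan-1-one | COCC(=O)c1c(O)c(OC)c(OC)cc1OC
A3 | direct plan | 3,5,7,8-tetramethoxy-4H-chromen-4-one | COc1coc2c(OC)c(OC)cc(OC)c2c1=O
A4 | direct plan | 1-bromo-2,4-dimethoxybenzene | COc1ccc(Br)c(OC)c1
A5 | direct plan | 2-(2,4-dimethoxyphenyl)-3,5,7,8-tetramethoxy-4H-chromen-4-one | COc1ccc(-c2oc3c(OC)c(OC)cc(OC)c3c(=O)c2OC)c(OC)c1
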